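**Plan**

- Retrosynthesis, in order: (a) the bond from lactone C3 to the benzylic CH2 of the dihydrobenzofuran half (enolate alkylation); (b) the ring oxygen O1 of the butyrolactone; (c) the two C–C bonds of the resulting cyclobutanone ([2+2] of dichloroketene with the allyl group of eugenol); (d) the C1–C2 bond of each 1,2-diarylpropane unit (aldol of one eugenol-derived arylacetic acid with O-silylated vanillin).
- Enabling feature: O1 lies between C2(=O) and the unsubstituted C5H2, so removing it leaves a 3-(arylmethyl)cyclobutanone whose two ring CH2 groups are diastereotopic; choosing one of them creates lactone C4.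
- Forward: eugenol gives a common arylacetic acid; its (S)-oxazolidinone imide gives the open diol wing by anti-aldol, then the cyclobutanone ring, then the butyrolactone ring by oxygen insertion. The same acid on the (R)-oxazolidinone gives the mirror-image diol, which closes to the dihydrobenzofuran ring and is trimmed to a benzylic bromide. Alkylation joins the halves and fluoride frees the six hydroxyls.
- Stereochemistry: the oxazolidinones set wing C1/C2 (1S,2S) and dihydrobenzofuran C3 (R); C2 (S) follows from trans-selective ring closure; the chiral phosphoric acid sets lactone C4 (R); C4 directs the trans alkylation at C3 (R).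

Key step: step 12

Abbreviations: TBS = tert-butyldimethylsilyl; TBSO = tert-butyldimethylsilyloxy; DCC = N,N'-dicyclohexylcarbodiimide; DMAP = 4-(dimethylamino)pyridine.
Assumption: the (S)-configured phosphoric acid is taken to favour the (R)-lactone, by analogy with simple 3-benzylcyclobutanones; the antipodal acid is equally accessible and would be used if the sense proved opposite.

**Route**

Step 1
Reactants: 1 eugenol (4-allyl-2-methoxyphenol)
Product: 2 4-allyl-2-bromo-6-methoxyphenol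
Conditions: NBS (1.0 equiv), i-Pr2NH (10 mol%), CH2Cl2, 0 °C, dark
Reagents that add atoms: N-bromosuccinimide, O=C1CCC(=O)N1Br
Why: Amine-catalysed electrophilic aromatic bromination goes ortho to the free phenol because the para position carries the allyl group, and cold, dark, anhydrous conditions should leave the terminal alkene alone.

Step 2
Reactants: 2 4-allyl-2-bromo-6-methoxyphenol
Product: 3 (4-allyl-2-bromo-6-methoxyphenoxy)(tert-butyl)dimethylsilane
Conditions: TBSCl, imidazole, DMF, rt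
Reagents that add atoms: tert-butyldimethylsilyl chloride, CC(C)(C)[Si](C)(C)Cl
Why: Imidazole-promoted silyl ether formation masks the phenol for the organometallic and enolate steps with a group that fluoride removes at the end.

Step 3
Reactants: 3 (4-allyl-2-bromo-6-methoxyphenoxy)(tert-butyl)dimethylsilane
Product: 4 tert-butyl 2-[5-allyl-2-(TBSO)-3-methoxyphenyl]acetate
Conditions: ClZnCH2CO2t-Bu (0.5 M in Et2O, 1.5 equiv), Pd2(dba)3 (2 mol%), XPhos (8 mol%), THF, 60 °C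
Reagents that add atoms: (2-tert-butoxy-2-oxoethyl)zinc chloride, CC(C)(C)OC(=O)C[Zn]Cl
Why: Negishi-type coupling of an aryl bromide with a Reformatsky reagent (α-arylation of a zinc ester enolate on zerovalent palladium) installs the acetate arm under conditions that tolerate the allyl group and the aryl silyl ether.

Step 4
Reactants: 4 tert-butyl 2-[5-allyl-2-(TBSO)-3-methoxyphenyl]acetate
Product: 5 2-[5-allyl-2-(TBSO)-3-methoxyphenyl]acetic acid
Conditions: TFA/CH2Cl2 (1:4), 0 °C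
Reagents that add atoms: none
Why: Acidolysis of the tert-butyl ester (loss of isobutene) is used in place of saponification because an aryl silyl ether tolerates cold TFA but not hydroxide.

Step 5
Reactants: 5 2-[5-allyl-2-(TBSO)-3-methoxyphenyl]acetic acid; 6 (S)-4-benzyl-1,3-oxazolidin-2-one
Product: 8 (4S)-3-{[5-allyl-2-(TBSO)-3-methoxyphenyl]acetyl}-4-benzyl-1,3-oxazolidin-2-one, via mixed pivalic anhydride 7 (not isolated)
Conditions: PivCl, Et3N, THF, −20 °C; then 6, LiCl, rt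
Reagents that add atoms: none
Why: Mixed-anhydride N-acylation of an oxazolidinone with LiCl-assisted acyl transfer is the standard way to attach the auxiliary to an arylacetic acid.

Step 6
Reactants: 9 vanillin
Product: 10 4-(TBSO)-3-methoxybenzaldehyde
Conditions: TBSCl, imidazole, CH2Cl2, rt
Reagents that add atoms: tert-butyldimethylsilyl chloride, CC(C)(C)[Si](C)(C)Cl
Why: Silyl ether formation at the phenol gives a non-enolisable aldehyde partner whose protecting group matches all the others.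

Step 7
Reactants: 8 (4S)-3-{[5-allyl-2-(TBSO)-3-methoxyphenyl]acetyl}-4-benzyl-1,3-oxazolidin-2-one; 10 4-(TBSO)-3-methoxybenzaldehyde
Product: 12 (4S)-3-{(2R,3S)-2-[5-allyl-2-(TBSO)-3-methoxyphenyl]-3-hydroxy-3-[4-(TBSO)-3-methoxyphenyl]propanoyl}-4-benzyl-1,3-oxazolidin-2-one, via trimethylsilyl ether 11 (not isolated)
Conditions: MgCl2 (20 mol%), Et3N (2 equiv), TMSCl (1.5 equiv), EtOAc, rt; then THF/1 M HCl (5:1), rt
Reagents that add atoms: none
Why: In this magnesium chloride-catalysed direct anti-aldol of an N-acyloxazolidinone (Evans-type auxiliary aldol) the chelated Z-enolate is attacked on the face away from the auxiliary benzyl group, which fixes the α-carbon as R, and the boat transition state places the carbinol anti (3S), while silyl trapping of the aldolate blocks retro-aldol.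

Step 8
Reactants: 12 (4S)-3-{(2R,3S)-2-[5-allyl-2-(TBSO)-3-methoxyphenyl]-3-hydroxy-3-[4-(TBSO)-3-methoxyphenyl]propanoyl}-4-benzyl-1,3-oxazolidin-2-one
Product: 13 (1S,2S)-2-[5-allyl-2-(TBSO)-3-methoxyphenyl]-1-[4-(TBSO)-3-methoxyphenyl]propane-1,3-diol
Conditions: LiBH4, MeOH (1 equiv), THF, 0 °C
Reagents that add atoms: none
Why: Reductive cleavage of the imide by hydride attack at the exocyclic carbonyl releases the 1,3-diol and the auxiliary without touching either stereocentre.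

Step 9
Reactants: 13 (1S,2S)-2-[5-allyl-2-(TBSO)-3-methoxyphenyl]-1-[4-(TBSO)-3-methoxyphenyl]propane-1,3-diol
Product: 14 (1S,2S)-2-[5-allyl-2-(TBSO)-3-methoxyphenyl]-1,3-bis(TBSO)-1-[4-(TBSO)-3-methoxyphenyl]propane
Conditions: TBSOTf, 2,6-lutidine, CH2Cl2, −78 → 0 °C
Reagents that add atoms: tert-butyldimethylsilyl triflate, CC(C)(C)[Si](C)(C)OS(=O)(=O)C(F)(F)F
Why: Silyl triflate/lutidine silylation covers the primary and the hindered benzylic hydroxyl so that no free OH meets the ketene, zinc, peroxide and enolate steps.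

Step 10
Reactants: 14 (1S,2S)-2-[5-allyl-2-(TBSO)-3-methoxyphenyl]-1,3-bis(TBSO)-1-[4-(TBSO)-3-methoxyphenyl]propane; 15 trichloroacetyl chloride
Product: 17 3-{3-[(1S,2S)-1,3-bis(TBSO)-1-(4-TBSO-3-methoxyphenyl)propan-2-yl]-4-(TBSO)-5-methoxybenzyl}-2,2-dichlorocyclobutan-1-one (both epimers at the ring CH), via dichloroketene 16 (not isolated)
Conditions: 15 (2.5 equiv, slow addition), Zn–Cu couple, Et2O/DME (10:1), rt
Reagents that add atoms: none
Why: The thermal [2+2] cycloaddition of dichloroketene with the terminal alkene joins the ketene carbonyl carbon to the CH2 terminus and the CCl2 carbon to the internal CH; the uncontrolled ring CH is of no consequence because it loses its stereogenicity in the next step, and DME ties up the ZnCl2 formed.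

Step 11
Reactants: 17 3-{3-[(1S,2S)-1,3-bis(TBSO)-1-(4-TBSO-3-methoxyphenyl)propan-2-yl]-4-(TBSO)-5-methoxybenzyl}-2,2-dichlorocyclobutan-1-one
Product: 18 3-{3-[(1S,2S)-1,3-bis(TBSO)-1-(4-TBSO-3-methoxyphenyl)propan-2-yl]-4-(TBSO)-5-methoxybenzyl}cyclobutan-1-one
Conditions: Zn dust, NH4Cl, MeOH, rt
Reagents that add atoms: none
Why: Reductive dechlorination of the α,α-dichloroketone by zinc under near-neutral proton supply gives the 3-substituted cyclobutanone, whose C3 is now only a prochiral centre flanked by two diastereotopic CH2 groups.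

Step 12
Reactants: 18 3-{3-[(1S,2S)-1,3-bis(TBSO)-1-(4-TBSO-3-methoxyphenyl)propan-2-yl]-4-(TBSO)-5-methoxybenzyl}cyclobutan-1-one
Product: 20 (4R)-4-{3-[(1S,2S)-1,3-bis(TBSO)-1-(4-TBSO-3-methoxyphenyl)propan-2-yl]-4-(TBSO)-5-methoxybenzyl}oxolan-2-one, via peroxy hemiketal 19 (not isolated)
Conditions: 30% aq H2O2 (1.5 equiv), (S)-3,3'-di(pyren-1-yl)-H8-BINOL hydrogen phosphate (10 mol%), CHCl3, −40 °C
Reagents that add atoms: hydrogen peroxide, OO
Why: The phosphoric acid activates the strained carbonyl, H2O2 adds to give a Criegee peroxy hemiketal held by hydrogen bonds in the chiral phosphate pocket, and the ring CH2 antiperiplanar to the O–O bond migrates to oxygen with loss of water. The closest known reaction type is the chiral phosphoric acid/aqueous H2O2 Baeyer–Villiger desymmetrisation of 3-aryl- and 3-benzylcyclobutanones. The five-membered lactone arises by ring expansion through a 1,2-shift that inserts oxygen into the four-membered ring, not by a cyclisation. The new stereocentre, lactone C4 (R), is set by the catalyst alone through its choice between the two diastereotopic CH2 groups, the wing stereocentres being too remote to help or to interfere. The selectivity needed is this group selection, with no regiochemical question because both α-carbons are CH2; ring strain lets dilute H2O2 react with the cyclobutanone while the silylated electron-rich arenes stay untouched.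

Step 13
Reactants: 5 2-[5-allyl-2-(TBSO)-3-methoxyphenyl]acetic acid; 21 (R)-4-benzyl-1,3-oxazolidin-2-one
Product: 23 (4R)-3-{[5-allyl-2-(TBSO)-3-methoxyphenyl]acetyl}-4-benzyl-1,3-oxazolidin-2-one, via O-acylisourea 22 (not isolated)
Conditions: 21 (1.0 equiv), DCC (1.1 equiv), DMAP (10 mol%), CH2Cl2, 0 °C → rt
Reagents that add atoms: none
Why: In this carbodiimide coupling (Steglich-type N-acylation) DCC converts the acid into its O-acylisourea and DMAP relays the acyl group to the oxazolidinone nitrogen, a direct coupling known for arylacetic acids that leaves the allyl group and the aryl silyl ether untouched.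

Step 14
Reactants: 23 (4R)-3-{[5-allyl-2-(TBSO)-3-methoxyphenyl]acetyl}-4-benzyl-1,3-oxazolidin-2-one; 10 4-(TBSO)-3-methoxybenzaldehyde
Product: 25 (4R)-3-{(2S,3R)-2-[5-allyl-2-(TBSO)-3-methoxyphenyl]-3-hydroxy-3-[4-(TBSO)-3-methoxyphenyl]propanoyl}-4-benzyl-1,3-oxazolidin-2-one, via trimethylsilyl ether 24 (not isolated)
Conditions: MgCl2 (20 mol%), Et3N (2 equiv), TMSCl (1.5 equiv), EtOAc, rt; then THF/1 M HCl (5:1), rt
Reagents that add atoms: none
Why: The same magnesium chloride-catalysed anti-aldol in the mirror-image series gives the (2S,3R) adduct through attack anti to the (R)-auxiliary benzyl group, and its α-carbon becomes C3 of the dihydrobenzofuran.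

Step 15
Reactants: 25 (4R)-3-{(2S,3R)-2-[5-allyl-2-(TBSO)-3-methoxyphenyl]-3-hydroxy-3-[4-(TBSO)-3-methoxyphenyl]propanoyl}-4-benzyl-1,3-oxazolidin-2-one
Product: 26 (1R,2R)-2-[5-allyl-2-(TBSO)-3-methoxyphenyl]-1-[4-(TBSO)-3-methoxyphenyl]propane-1,3-diol
Conditions: LiBH4, MeOH (1 equiv), THF, 0 °C
Reagents that add atoms: none
Why: Reductive cleavage of the imide with LiBH4 gives the diol and returns the auxiliary.

Step 16
Reactants: 26 (1R,2R)-2-[5-allyl-2-(TBSO)-3-methoxyphenyl]-1-[4-(TBSO)-3-methoxyphenyl]propane-1,3-diol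
Product: 28 4-[(2S,3R)-5-allyl-3-(hydroxymethyl)-7-methoxy-2,3-dihydro-1-benzofuran-2-yl]-2-methoxyphenol, via desilylated tetraol 27 (not isolated)
Conditions: n-Bu4NF (2.2 equiv), THF, 0 °C; then TsOH·H2O (3 equiv), 0 °C → rt
Reagents that add atoms: none
Why: Fluoride frees both phenols, then acid ionises the para-hydroxybenzylic alcohol to a quinone methide-type cation that the ortho phenol captures in a 5-exo closure (acid-mediated cyclodehydration to a phenylcoumaran), and the 2-aryl group settles trans to the hydroxymethyl group on the fixed (3R) centre to give (2S,3R).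

Step 17
Reactants: 28 4-[(2S,3R)-5-allyl-3-(hydroxymethyl)-7-methoxy-2,3-dihydro-1-benzofuran-2-yl]-2-methoxyphenol
Product: 29 (2S,3R)-5-allyl-2-[4-(TBSO)-3-methoxyphenyl]-3-[(TBSO)methyl]-7-methoxy-2,3-dihydro-1-benzofuran
Conditions: TBSCl (2.5 equiv), imidazole, DMF, rt
Reagents that add atoms: tert-butyldimethylsilyl chloride, CC(C)(C)[Si](C)(C)Cl
Why: One silylation covers the phenol and the primary alcohol, so this half carries the same fluoride-labile groups as the wing half.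

Step 18
Reactants: 29 (2S,3R)-5-allyl-2-[4-(TBSO)-3-methoxyphenyl]-3-[(TBSO)methyl]-7-methoxy-2,3-dihydro-1-benzofuran
Product: 30 (2S,3R)-2-[4-(TBSO)-3-methoxyphenyl]-3-[(TBSO)methyl]-7-methoxy-5-[(E)-prop-1-enyl]-2,3-dihydro-1-benzofuran
Conditions: RuHCl(CO)(PPh3)3 (3 mol%), toluene, 80 °C
Reagents that add atoms: none
Why: Metal hydride-catalysed alkene isomerisation (hydrometalation/β-hydride elimination) moves the double bond into conjugation with the arene, the thermodynamic sink, under neutral conditions.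

Step 19
Reactants: 30 (2S,3R)-2-[4-(TBSO)-3-methoxyphenyl]-3-[(TBSO)methyl]-7-methoxy-5-[(E)-prop-1-enyl]-2,3-dihydro-1-benzofuran
Product: 33 {(2S,3R)-2-[4-(TBSO)-3-methoxyphenyl]-3-[(TBSO)methyl]-7-methoxy-2,3-dihydro-1-benzofuran-5-yl}methanol, via ozonide 31 (not isolated), via aldehyde 32 (not isolated)
Conditions: O3, CH2Cl2, −78 °C (Sudan Red indicator); then NaBH4, MeOH, −78 → 0 °C
Reagents that add atoms: ozone, [O-][O+]=O
Why: Ozonolysis with reductive NaBH4 work-up cleaves the styrenyl double bond, which reacts far faster than the arenes when ozone is stopped at the indicator end point, and delivers the benzylic alcohol directly.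

Step 20
Reactants: 33 {(2S,3R)-2-[4-(TBSO)-3-methoxyphenyl]-3-[(TBSO)methyl]-7-methoxy-2,3-dihydro-1-benzofuran-5-yl}methanol
Product: 34 (2S,3R)-5-(bromomethyl)-2-[4-(TBSO)-3-methoxyphenyl]-3-[(TBSO)methyl]-7-methoxy-2,3-dihydro-1-benzofuran
Conditions: CBr4, PPh3, CH2Cl2, 0 °C; used crude at once
Reagents that add atoms: carbon tetrabromide, BrC(Br)(Br)Br
Why: The Appel reaction converts the benzylic alcohol into the bromide under neutral conditions that spare the silyl ethers.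

Step 21
Reactants: 20 (4R)-4-{3-[(1S,2S)-1,3-bis(TBSO)-1-(4-TBSO-3-methoxyphenyl)propan-2-yl]-4-(TBSO)-5-methoxybenzyl}oxolan-2-one; 34 (2S,3R)-5-(bromomethyl)-2-[4-(TBSO)-3-methoxyphenyl]-3-[(TBSO)methyl]-7-methoxy-2,3-dihydro-1-benzofuran
Product: 36 (3R,4R)-4-{3-[(1S,2S)-1,3-bis(TBSO)-1-(4-TBSO-3-methoxyphenyl)propan-2-yl]-4-(TBSO)-5-methoxybenzyl}-3-({(2S,3R)-2-[4-(TBSO)-3-methoxyphenyl]-3-[(TBSO)methyl]-7-methoxy-2,3-dihydro-1-benzofuran-5-yl}methyl)oxolan-2-one, via lithium enolate 35 (not isolated)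
Conditions: LiN(SiMe3)2 (1.1 equiv), THF, −78 °C; then 34, DMPU, −78 → −40 °C
Reagents that add atoms: none
Why: In this alkylation of a butyrolactone lithium enolate with a benzylic bromide the electrophile approaches the enolate face opposite the C4 arylmethyl group, setting C3 as R (trans), as is general for β-substituted butyrolactones.

Step 22
Reactants: 36 (3R,4R)-4-{3-[(1S,2S)-1,3-bis(TBSO)-1-(4-TBSO-3-methoxyphenyl)propan-2-yl]-4-(TBSO)-5-methoxybenzyl}-3-({(2S,3R)-2-[4-(TBSO)-3-methoxyphenyl]-3-[(TBSO)methyl]-7-methoxy-2,3-dihydro-1-benzofuran-5-yl}methyl)oxolan-2-one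
Product: 37 CNP0199264.2, (3R,4R)-4-{3-[(1S,2S)-1,3-dihydroxy-1-(4-hydroxy-3-methoxyphenyl)propan-2-yl]-4-hydroxy-5-methoxybenzyl}-3-{[(2S,3R)-2-(4-hydroxy-3-methoxyphenyl)-3-(hydroxymethyl)-7-methoxy-2,3-dihydro-1-benzofuran-5-yl]methyl}oxolan-2-one
Conditions: n-Bu4NF/AcOH (1:1, 9 equiv), THF, 0 °C → rt
Reagents that add atoms: none
Why: Buffered fluoride desilylation removes all six TBS groups while keeping the medium near neutral, so that neither acid-induced closure of the open diol wing onto its ortho phenol nor base-induced epimerisation or opening of the lactone should intervene.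

**Compound list**

1 | eugenol (4-allyl-2-methoxyphenol) | COc1cc(CC=C)ccc1O | starting material
2 | 4-allyl-2-bromo-6-methoxyphenol | COc1cc(CC=C)cc(Br)c1O | intermediate
3 | (4-allyl-2-bromo-6-methoxyphenoxy)(tert-butyl)dimethylsilane | COc1cc(CC=C)cc(Br)c1O[Si](C)(C)C(C)(C)C | intermediate
4 | tert-butyl 2-[5-allyl-2-(TBSO)-3-methoxyphenyl]acetate | COc1cc(CC=C)cc(CC(=O)OC(C)(C)C)c1O[Si](C)(C)C(C)(C)C | intermediate
5 | 2-[5-allyl-2-(TBSO)-3-methoxyphenyl]acetic acid | COc1cc(CC=C)cc(CC(=O)O)c1O[Si](C)(C)C(C)(C)C | intermediate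
6 | (S)-4-benzyl-1,3-oxazolidin-2-one | O=C1OC[C@H](Cc2ccccc2)N1 | starting material
7 | mixed anhydride of 5 and pivalic acid | COc1cc(CC=C)cc(CC(=O)OC(=O)C(C)(C)C)c1O[Si](C)(C)C(C)(C)C | intermediate
8 | (4S)-3-{[5-allyl-2-(TBSO)-3-methoxyphenyl]acetyl}-4-benzyl-1,3-oxazolidin-2-one | COc1cc(CC=C)cc(CC(=O)N2[C@@H](Cc3ccccc3)COC2=O)c1O[Si](C)(C)C(C)(C)C | intermediate
9 | vanillin | COc1cc(C=O)ccc1O | starting material
10 | 4-(TBSO)-3-methoxybenzaldehyde | COc1cc(C=O)ccc1O[Si](C)(C)C(C)(C)C | intermediate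
11 | O-trimethylsilyl ether of aldol adduct 12 | COc1cc([C@@H](O[Si](C)(C)C)[C@H](C(=O)N2[C@@H](Cc3ccccc3)COC2=O)c2cc(CC=C)cc(OC)c2O[Si](C)(C)C(C)(C)C)ccc1O[Si](C)(C)C(C)(C)C | intermediate
12 | (4S)-3-{(2R,3S)-2-[5-allyl-2-(TBSO)-3-methoxyphenyl]-3-hydroxy-3-[4-(TBSO)-3-methoxyphenyl]propanoyl}-4-benzyl-1,3-oxazolidin-2-one | COc1cc([C@@H](O)[C@H](C(=O)N2[C@@H](Cc3ccccc3)COC2=O)c2cc(CC=C)cc(OC)c2O[Si](C)(C)C(C)(C)C)ccc1O[Si](C)(C)C(C)(C)C | intermediate
13 | (1S,2S)-2-[5-allyl-2-(TBSO)-3-methoxyphenyl]-1-[4-(TBSO)-3-methoxyphenyl]propane-1,3-diol | COc1cc([C@@H](O)[C@H](CO)c2cc(CC=C)cc(OC)c2O[Si](C)(C)C(C)(C)C)ccc1O[Si](C)(C)C(C)(C)C | intermediate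
14 | (1S,2S)-2-[5-allyl-2-(TBSO)-3-methoxyphenyl]-1,3-bis(TBSO)-1-[4-(TBSO)-3-methoxyphenyl]propane | COc1cc([C@@H](O[Si](C)(C)C(C)(C)C)[C@H](CO[Si](C)(C)C(C)(C)C)c2cc(CC=C)cc(OC)c2O[Si](C)(C)C(C)(C)C)ccc1O[Si](C)(C)C(C)(C)C | intermediate
15 | trichloroacetyl chloride | ClC(Cl)(Cl)C(=O)Cl | starting material
16 | dichloroketene | ClC(Cl)=C=O | intermediate
17 | wing-bearing 3-(arylmethyl)-2,2-dichlorocyclobutan-1-one (both epimers at the ring CH) | COc1cc([C@@H](O[Si](C)(C)C(C)(C)C)[C@H](CO[Si](C)(C)C(C)(C)C)c2cc(CC3CC(=O)C3(Cl)Cl)cc(OC)c2O[Si](C)(C)C(C)(C)C)ccc1O[Si](C)(C)C(C)(C)C | intermediate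
18 | 3-{3-[(1S,2S)-1,3-bis(TBSO)-1-(4-TBSO-3-methoxyphenyl)propan-2-yl]-4-(TBSO)-5-methoxybenzyl}cyclobutan-1-one | COc1cc([C@@H](O[Si](C)(C)C(C)(C)C)[C@H](CO[Si](C)(C)C(C)(C)C)c2cc(CC3CC(=O)C3)cc(OC)c2O[Si](C)(C)C(C)(C)C)ccc1O[Si](C)(C)C(C)(C)C | intermediate
19 | Criegee peroxy hemiketal of 18 (1-hydroperoxycyclobutan-1-ol, ring configuration undefined) | COc1cc([C@@H](O[Si](C)(C)C(C)(C)C)[C@H](CO[Si](C)(C)C(C)(C)C)c2cc(CC3CC(O)(OO)C3)cc(OC)c2O[Si](C)(C)C(C)(C)C)ccc1O[Si](C)(C)C(C)(C)C | intermediate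
20 | (4R)-4-{3-[(1S,2S)-1,3-bis(TBSO)-1-(4-TBSO-3-methoxyphenyl)propan-2-yl]-4-(TBSO)-5-methoxybenzyl}oxolan-2-one | COc1cc([C@@H](O[Si](C)(C)C(C)(C)C)[C@H](CO[Si](C)(C)C(C)(C)C)c2cc(C[C@H]3COC(=O)C3)cc(OC)c2O[Si](C)(C)C(C)(C)C)ccc1O[Si](C)(C)C(C)(C)C | intermediate
21 | (R)-4-benzyl-1,3-oxazolidin-2-one | O=C1OC[C@@H](Cc2ccccc2)N1 | starting material
22 | O-acylisourea of acid 5 and DCC | COc1cc(CC=C)cc(CC(=O)OC(=NC2CCCCC2)NC2CCCCC2)c1O[Si](C)(C)C(C)(C)C | intermediate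
23 | (4R)-3-{[5-allyl-2-(TBSO)-3-methoxyphenyl]acetyl}-4-benzyl-1,3-oxazolidin-2-one | COc1cc(CC=C)cc(CC(=O)N2[C@H](Cc3ccccc3)COC2=O)c1O[Si](C)(C)C(C)(C)C | intermediate
24 | O-trimethylsilyl ether of aldol adduct 25 | COc1cc([C@H](O[Si](C)(C)C)[C@@H](C(=O)N2[C@H](Cc3ccccc3)COC2=O)c2cc(CC=C)cc(OC)c2O[Si](C)(C)C(C)(C)C)ccc1O[Si](C)(C)C(C)(C)C | intermediate
25 | (4R)-3-{(2S,3R)-2-[5-allyl-2-(TBSO)-3-methoxyphenyl]-3-hydroxy-3-[4-(TBSO)-3-methoxyphenyl]propanoyl}-4-benzyl-1,3-oxazolidin-2-one | COc1cc([C@H](O)[C@@H](C(=O)N2[C@H](Cc3ccccc3)COC2=O)c2cc(CC=C)cc(OC)c2O[Si](C)(C)C(C)(C)C)ccc1O[Si](C)(C)C(C)(C)C | intermediate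
26 | (1R,2R)-2-[5-allyl-2-(TBSO)-3-methoxyphenyl]-1-[4-(TBSO)-3-methoxyphenyl]propane-1,3-diol | COc1cc([C@H](O)[C@@H](CO)c2cc(CC=C)cc(OC)c2O[Si](C)(C)C(C)(C)C)ccc1O[Si](C)(C)C(C)(C)C | intermediate
27 | (1R,2R)-2-(5-allyl-2-hydroxy-3-methoxyphenyl)-1-(4-hydroxy-3-methoxyphenyl)propane-1,3-diol | COc1cc([C@H](O)[C@@H](CO)c2cc(CC=C)cc(OC)c2O)ccc1O | intermediate
28 | 4-[(2S,3R)-5-allyl-3-(hydroxymethyl)-7-methoxy-2,3-dihydro-1-benzofuran-2-yl]-2-methoxyphenol | C=CCc1cc(OC)c2c(c1)[C@H](CO)[C@@H](c1ccc(O)c(OC)c1)O2 | intermediate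
29 | (2S,3R)-5-allyl-2-[4-(TBSO)-3-methoxyphenyl]-3-[(TBSO)methyl]-7-methoxy-2,3-dihydro-1-benzofuran | C=CCc1cc(OC)c2c(c1)[C@H](CO[Si](C)(C)C(C)(C)C)[C@@H](c1ccc(O[Si](C)(C)C(C)(C)C)c(OC)c1)O2 | intermediate
30 | (2S,3R)-2-[4-(TBSO)-3-methoxyphenyl]-3-[(TBSO)methyl]-7-methoxy-5-[(E)-prop-1-enyl]-2,3-dihydro-1-benzofuran | C/C=C/c1cc(OC)c2c(c1)[C@H](CO[Si](C)(C)C(C)(C)C)[C@@H](c1ccc(O[Si](C)(C)C(C)(C)C)c(OC)c1)O2 | intermediate
31 | ozonide of 30 (3-methyl-5-aryl-1,2,4-trioxolane) | CC1OC(c2cc(OC)c3c(c2)[C@H](CO[Si](C)(C)C(C)(C)C)[C@@H](c2ccc(O[Si](C)(C)C(C)(C)C)c(OC)c2)O3)OO1 | intermediate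
32 | (2S,3R)-2-[4-(TBSO)-3-methoxyphenyl]-3-[(TBSO)methyl]-7-methoxy-2,3-dihydro-1-benzofuran-5-carbaldehyde | O=Cc1cc(OC)c2c(c1)[C@H](CO[Si](C)(C)C(C)(C)C)[C@@H](c1ccc(O[Si](C)(C)C(C)(C)C)c(OC)c1)O2 | intermediate
33 | {(2S,3R)-2-[4-(TBSO)-3-methoxyphenyl]-3-[(TBSO)methyl]-7-methoxy-2,3-dihydro-1-benzofuran-5-yl}methanol | OCc1cc(OC)c2c(c1)[C@H](CO[Si](C)(C)C(C)(C)C)[C@@H](c1ccc(O[Si](C)(C)C(C)(C)C)c(OC)c1)O2 | intermediate
34 | (2S,3R)-5-(bromomethyl)-2-[4-(TBSO)-3-methoxyphenyl]-3-[(TBSO)methyl]-7-methoxy-2,3-dihydro-1-benzofuran | BrCc1cc(OC)c2c(c1)[C@H](CO[Si](C)(C)C(C)(C)C)[C@@H](c1ccc(O[Si](C)(C)C(C)(C)C)c(OC)c1)O2 | intermediate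
35 | lithium enolate of lactone 20 | COc1cc([C@@H](O[Si](C)(C)C(C)(C)C)[C@H](CO[Si](C)(C)C(C)(C)C)c2cc(C[C@H]3COC(O[Li])=C3)cc(OC)c2O[Si](C)(C)C(C)(C)C)ccc1O[Si](C)(C)C(C)(C)C | intermediate
36 | hexakis-TBS ether of the target: (3R,4R)-lactone with (1S,2S) wing and (2S,3R) dihydrobenzofuran | COc1cc([C@@H](O[Si](C)(C)C(C)(C)C)[C@H](CO[Si](C)(C)C(C)(C)C)c2cc(C[C@H]3COC(=O)[C@@H]3Cc3cc(OC)c4c(c3)[C@H](CO[Si](C)(C)C(C)(C)C)[C@@H](c3ccc(O[Si](C)(C)C(C)(C)C)c(OC)c3)O4)cc(OC)c2O[Si](C)(C)C(C)(C)C)ccc1O[Si](C)(C)C(C)(C)C | intermediate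
37 | CNP0199264.2 | COc1cc([C@@H](O)[C@H](CO)c2cc(C[C@H]3COC(=O)[C@@H]3Cc3cc(OC)c4c(c3)[C@H](CO)[C@@H](c3ccc(O)c(OC)c3)O4)cc(OC)c2O)ccc1O | target

**Step count and risks**

Total steps: 22. Longest linear sequence: 14 steps (steps 1–4, then 13–22).

1. Step 12. The catalyst may discriminate incompletely between the two diastereotopic ring CH2 groups, since benzyl-type 3-substituents are recognised less well than 3-aryl ones and the substrate is bulky. This would give C4 epimers that differ only at a remote centre and are hard to separate. The fallback sets out from 14 and returns at 20, replacing the oxygen insertion by an auxiliary-controlled alkylation. Hydroboration–oxidation of the allyl group (9-BBN, THF; NaBO3·4H2O) would give the wing-bearing 3-arylpropan-1-ol F1, and TEMPO/PhI(OAc)2 oxidation in aqueous MeCN would give the 3-arylpropanoic acid F2. Mixed-anhydride acylation of 6 would give the (4S)-N-(3-arylpropanoyl)oxazolidinone F3. NaN(SiMe3)2 and tert-butyl bromoacetate at −78 °C would alkylate the chelated Z-enolate anti to the auxiliary benzyl group to give the (R)-configured succinate imide F4. LiBH4 would cleave the auxiliary to the hydroxy tert-butyl ester F5, and catalytic camphorsulfonic acid in warm toluene would close F5 to lactone 20.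

2. Step 7. The hindered ortho-silyloxy aryl enolate may add slowly to the electron-rich aldehyde, or the chelated boat transition state may lose anti or facial selectivity. Step 14 is less exposed, because the later ring closure corrects the benzylic centre. The fallback sets out from 23 and 10 and returns at 14; it makes the syn adduct and inverts the carbinol. A dibutylboron triflate syn-aldol (Bu2BOTf, i-Pr2NEt, CH2Cl2, −78 → 0 °C) would give the (4R)-imide syn adduct with (2R,3R) configuration F6, and LiBH4 would reduce it to the (1R,2S) syn diol F7. TBSCl/imidazole would give the primary silyl ether F8. Mitsunobu inversion (4-nitrobenzoic acid, PPh3, DIAD, toluene, −20 °C) would give the (1S,2S) 4-nitrobenzoate F9, and LiBH4 would release the (1S,2S) secondary alcohol F10. TBSOTf/2,6-lutidine would then give 14.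

3. Step 21. The electron-rich benzylic bromide may ionise and decompose before C-alkylation, or the enolate may react at oxygen or twice. The fallback sets out from 20 and 30 and returns at 36, replacing the alkylation by an aldol condensation and conjugate reduction. Ozonolysis of 30 with Me2S work-up would give aldehyde 32, this time isolated. Enolate 35 would add to 32 to give the β-hydroxy lactone F11 (mixture at the two new centres), and MsCl/Et3N then DBU would dehydrate it to the (E)-benzylidene lactone F12. Conjugate reduction with NaBH4/NiCl2·6H2O in MeOH/THF, followed by DBU equilibration to the more stable trans isomer, would give 36.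

**Further compounds**

F1 | step 12 | 3-{3-[(1S,2S)-1,3-bis(TBSO)-1-(4-TBSO-3-methoxyphenyl)propan-2-yl]-4-(TBSO)-5-methoxyphenyl}propan-1-ol | COc1cc([C@@H](O[Si](C)(C)C(C)(C)C)[C@H](CO[Si](C)(C)C(C)(C)C)c2cc(CCCO)cc(OC)c2O[Si](C)(C)C(C)(C)C)ccc1O[Si](C)(C)C(C)(C)C
F2 | step 12 | 3-{3-[(1S,2S)-1,3-bis(TBSO)-1-(4-TBSO-3-methoxyphenyl)propan-2-yl]-4-(TBSO)-5-methoxyphenyl}propanoic acid | COc1cc([C@@H](O[Si](C)(C)C(C)(C)C)[C@H](CO[Si](C)(C)C(C)(C)C)c2cc(CCC(=O)O)cc(OC)c2O[Si](C)(C)C(C)(C)C)ccc1O[Si](C)(C)C(C)(C)C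
F3 | step 12 | (4S)-4-benzyl-3-(3-arylpropanoyl)-1,3-oxazolidin-2-one derived from F2 | COc1cc([C@@H](O[Si](C)(C)C(C)(C)C)[C@H](CO[Si](C)(C)C(C)(C)C)c2cc(CCC(=O)N3[C@@H](Cc4ccccc4)COC3=O)cc(OC)c2O[Si](C)(C)C(C)(C)C)ccc1O[Si](C)(C)C(C)(C)C
F4 | step 12 | tert-butyl (3R)-4-aryl-3-{[(4S)-4-benzyl-2-oxo-1,3-oxazolidin-3-yl]carbonyl}butanoate | COc1cc([C@@H](O[Si](C)(C)C(C)(C)C)[C@H](CO[Si](C)(C)C(C)(C)C)c2cc(C[C@@H](C(=O)N3[C@@H](Cc4ccccc4)COC3=O)CC(=O)OC(C)(C)C)cc(OC)c2O[Si](C)(C)C(C)(C)C)ccc1O[Si](C)(C)C(C)(C)C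
F5 | step 12 | tert-butyl (3R)-4-aryl-3-(hydroxymethyl)butanoate | COc1cc([C@@H](O[Si](C)(C)C(C)(C)C)[C@H](CO[Si](C)(C)C(C)(C)C)c2cc(C[C@@H](CO)CC(=O)OC(C)(C)C)cc(OC)c2O[Si](C)(C)C(C)(C)C)ccc1O[Si](C)(C)C(C)(C)C
F6 | step 7 | (4R)-3-{(2R,3R)-2-[5-allyl-2-(TBSO)-3-methoxyphenyl]-3-hydroxy-3-[4-(TBSO)-3-methoxyphenyl]propanoyl}-4-benzyl-1,3-oxazolidin-2-one | COc1cc([C@H](O)[C@H](C(=O)N2[C@H](Cc3ccccc3)COC2=O)c2cc(CC=C)cc(OC)c2O[Si](C)(C)C(C)(C)C)ccc1O[Si](C)(C)C(C)(C)C
F7 | step 7 | (1R,2S)-2-[5-allyl-2-(TBSO)-3-methoxyphenyl]-1-[4-(TBSO)-3-methoxyphenyl]propane-1,3-diol | COc1cc([C@H](O)[C@H](CO)c2cc(CC=C)cc(OC)c2O[Si](C)(C)C(C)(C)C)ccc1O[Si](C)(C)C(C)(C)C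
F8 | step 7 | (1R,2S)-2-[5-allyl-2-(TBSO)-3-methoxyphenyl]-3-(TBSO)-1-[4-(TBSO)-3-methoxyphenyl]propan-1-ol | COc1cc([C@H](O)[C@H](CO[Si](C)(C)C(C)(C)C)c2cc(CC=C)cc(OC)c2O[Si](C)(C)C(C)(C)C)ccc1O[Si](C)(C)C(C)(C)C
F9 | step 7 | (1S,2S)-2-[5-allyl-2-(TBSO)-3-methoxyphenyl]-3-(TBSO)-1-[4-(TBSO)-3-methoxyphenyl]propyl 4-nitrobenzoate | COc1cc([C@@H](OC(=O)c3ccc(cc3)[N+](=O)[O-])[C@H](CO[Si](C)(C)C(C)(C)C)c2cc(CC=C)cc(OC)c2O[Si](C)(C)C(C)(C)C)ccc1O[Si](C)(C)C(C)(C)C
F10 | step 7 | (1S,2S)-2-[5-allyl-2-(TBSO)-3-methoxyphenyl]-3-(TBSO)-1-[4-(TBSO)-3-methoxyphenyl]propan-1-ol | COc1cc([C@@H](O)[C@H](CO[Si](C)(C)C(C)(C)C)c2cc(CC=C)cc(OC)c2O[Si](C)(C)C(C)(C)C)ccc1O[Si](C)(C)C(C)(C)C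
F11 | step 21 | aldol adduct of 20 and 32: 3-[aryl(hydroxy)methyl] lactone (mixture at C3 and the carbinol) | COc1cc([C@@H](O[Si](C)(C)C(C)(C)C)[C@H](CO[Si](C)(C)C(C)(C)C)c2cc(C[C@H]3COC(=O)C3C(O)c3cc(OC)c4c(c3)[C@H](CO[Si](C)(C)C(C)(C)C)[C@@H](c3ccc(O[Si](C)(C)C(C)(C)C)c(OC)c3)O4)cc(OC)c2O[Si](C)(C)C(C)(C)C)ccc1O[Si](C)(C)C(C)(C)C
F12 | step 21 | (E)-3-benzylidene lactone from F11 | COc1cc([C@@H](O[Si](C)(C)C(C)(C)C)[C@H](CO[Si](C)(C)C(C)(C)C)c2cc(C[C@H]3COC(=O)/C3=C/c3cc(OC)c4c(c3)[C@H](CO[Si](C)(C)C(C)(C)C)[C@@H](c3ccc(O[Si](C)(C)C(C)(C)C)c(OC)c3)O4)cc(OC)c2O[Si](C)(C)C(C)(C)C)ccc1O[Si](C)(C)C(C)(C)C
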